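## Structural features

The target is a flavonol: a 4H-chromen-4-one (benzene ring A fused to pyranone ring C) with a 4-hydroxyphenyl ring B on C2 and a hydroxyl on C3. Ring A is substituted on every carbon but C8, with hydroxyls on C5 and C6 and a sulfate monoester on O7. There is no stereocentre, so the problem is one of connectivity and of telling five oxygens apart, exactly one of which (O7) must end as the sulfate. The aryl O–SO3H group is the fragile element: it is lost in acid and cannot be carried through strong base or carbanion chemistry, so it must come late and masked. The free 5,6-dihydroxy-7-oxy ring is a pyrogallol-type arene that oxidises easily, and the C2=C3 bond must survive the final reduction. The real difficulty is the 5,6,7-trioxygenation next to O1 on C8a, because classical flavone syntheses need a phenol oxygen already on C8a of an unsymmetrically protected tetraoxygenated arene. The key step uses the fact that C4, C4a, C5, C6 and C7 with O5, O6 and O7 form a 2,3,4-trioxygenated benzoyl group. Its 4-oxygen (O7) is set apart by acidity, and its only free ortho carbon, para to O6, is C8a, the carbon that must be bonded to O1.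

## Logic of the disconnections

**13 back to 11.** The four O–CH2Ph bonds on O3, O5, O6 and O4' and the S–OCH2CCl3 bond are cut together; 12 is only the salt through which 13 is released. All five groups fall to one mild reduction, so the sulfate never meets acid or strong base and the air-sensitive polyphenol exists only at the end. The forward step must cleave C–O and C–Cl bonds without touching C2=C3 or the aryl O–S bond.

**11 back to 10.** The O7–S bond is cut. A neutral sulfate diester can be purified and is inert until the last step. The demand is that 10 has one free hydroxyl only, on O7.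

**10 back to 9.** The O7–CH2OCH3 bond is cut. An acetal on O7 is the one group removable without disturbing four benzyl ethers. The forward acid treatment must be mild enough to spare the benzyl ether on O5, which lies peri to the carbonyl.

**9 back to 8.** The O1–C8a bond is cut, opening ring C to an acyclic 1,3-dicarbonyl enol. Ring A becomes a plain 2,3,4-trioxygenated benzoyl group with hydrogen on C8a, so no oxygen or halogen has to be placed there beforehand. The forward step must join an enol oxygen to one specific aryl C–H, in preference to the ortho C–H bonds of ring B, without oxidising the rest of the molecule.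

**8 back to 6 and 7.** The bond between the central carbon and its benzyloxy oxygen is cut. This brings in O3 already protected, on a carbon that is easy to activate as a diazo compound. The carbenoid must be captured by the external alcohol faster than by the neighbouring aryl benzyl ether.

**6 back to 5.** The C=N2 bond is cut, returning a 1,3-diketone with a doubly activated methylene. The transfer must be done with a mild base so that neither aryl ketone is cleaved.

**5 back to 3 and 4.** The C–C bond between the methylene carbon and the ring B carbonyl is cut, dividing the skeleton into a methyl ketone carrying ring A and an ester carrying ring B. Only one partner can enolise, so the condensation has a single sense.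

**3 back to 2 and to 1.** The two O–CH2Ph bonds on the future O5 and O6, then the O–CH2OCH3 bond on the future O7, are cut. This arrives at 1, where all three oxygens and the acyl carbon are in place. The first forward alkylation must stop at the most acidic hydroxyl, para to the acetyl group.

## Other disconnections considered

**Alternative 1:** The cut runs through ring A at C7–C8 and C5–C6, so ring A is grown on a finished ring C.
- **Forward step:** LiN(SiMe3)2 would deprotonate the 2-methyl group of the pyranone ester A1. The vinylogous enolate would be acylated by the glycolate ester A2 (C7–C8). A second deprotonation at the benzyloxy-bearing carbon would close onto the neighbouring ester (Dieckmann-type, C5–C6), and enolisation would give A3.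
- **In favour:** Two C–C bonds and ring A form in one flask by ordinary carbonyl chemistry. Every ring A oxygen is fixed by connectivity. A3 has O6 benzylated and O5, O7 free, and O5 is silenced by its hydrogen bond to C4=O, so sulfation of O7 could follow at once.
- **Against:** A1 is a fully substituted pyranone needing a synthesis about as long as the whole approach to 8. After the first acylation the most acidic site is the C8 methylene, so closure must come from a dianion at the less acidic ether carbon. A2 can self-condense, and hard bases can open the pyranone.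
- **Comparison:** On mechanism, precedent and regiochemical certainty Alternative 1 is the better plan, since nothing in it goes beyond known reaction types. Its endgame is shorter by one step. In distinguishing O7 it is the equal of the chosen plan (chelation instead of acidity). On overall step economy and availability of materials the chosen plan should be ahead, because its ring A is bought complete.

**Alternative 2:** The cut is C4–C4a, with O1–C8a made earlier as an aryl enol ether.
- **Forward step:** (CF3CO)2O would turn the acrylic acid A4 into a mixed anhydride that acylates the ortho carbon of the aryloxy ring (intramolecular Friedel–Crafts), giving A5.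
- **In favour:** This is a classical chromone closure onto a strongly activated ring. The aryloxy ring is symmetrical, so both ortho carbons are the same. O1 enters as an ordinary phenol.
- **Against:** A4 is a tetrasubstituted enol ether that must hold aryloxy and carboxyl cis, and it is acid-sensitive under the activating conditions. Its two halves each need several steps. In A5, O5 and O7 carry the same allyl group, so both must be removed before chelation of O5 can direct sulfation to O7.
- **Comparison:** In regiocontrol and precedent Alternative 2 is better than the chosen plan. The endgame is equal in length (one deprotection, sulfation, hydrogenolysis). It is more convergent, but the way to its cyclisation substrate is longer, and the chosen plan distinguishes O7 from the first step.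

**Alternative 3:** The cut is C4a–C5, with C5 to C8 traced back to a squaric acid derivative.
- **Forward step:** Heating the cyclobutenone A6 (racemic at its sp3 carbon) in toluene would open it to a dienylketene. 6π electrocyclisation would join the ketene carbon to C4a, and enolisation would give A7 with a free 5-OH.
- **In favour:** No reagent, neutral conditions, and a substitution pattern fixed by connectivity. The 5-OH appears unprotected and chelated.
- **Against:** O6 and O7 carry the same 4-methoxybenzyl group, so the one oxygen that must be unique is not distinguished. Sulfation would have to choose O7 over the neighbouring O6 unaided. A6 needs hydrogen, not hydroxyl, on its sp3 carbon, so the usual squarate adduct would have to be deoxygenated. The pyranone must also be metallated at the future C8a.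
- **Comparison:** On mechanism Alternative 3 is better: a known thermal cascade, no oxidant, no choice between two aryl rings. It equals Alternative 1 and betters the chosen plan in delivering 5-OH without a protecting group. It is worse on the distinction of O7, the central structural problem, and it should be longer.

Key step: step 6

Assumption: the target is taken as the hydrogen sulfate as drawn; it is released from its ammonium salt only at the very end, because aryl sulfate monoesters are best handled as salts.

## Route

Step 1
Reactants: 1 1-(2,3,4-trihydroxyphenyl)ethan-1-one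
Product: 2 1-[2,3-dihydroxy-4-(methoxymethoxy)phenyl]ethan-1-one
Conditions: MOMCl (1.05 equiv), K2CO3 (1.1 equiv), acetone, 0 °C to rt
Reagents that add atoms: chloro(methoxy)methane, COCCl
Why: Williamson-type O-alkylation of the monophenoxide; the 4-OH, para to the acetyl group, is the most acidic and is the one ionised by one equivalent of base, while the 2-OH is held in a hydrogen bond to the carbonyl and the 3-OH is flanked on both sides.

Step 2
Reactants: 2 1-[2,3-dihydroxy-4-(methoxymethoxy)phenyl]ethan-1-one
Product: 3 1-[2,3-bis(benzyloxy)-4-(methoxymethoxy)phenyl]ethan-1-one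
Conditions: BnBr (2.6 equiv), K2CO3 (3 equiv), DMF, 60 °C
Reagents that add atoms: benzyl bromide, BrCc1ccccc1
Why: Williamson etherification of both remaining phenols; excess reagent and heat are used because the chelated 2-OH reacts slowly, and the MOM acetal is stable to base.

Step 3
Reactants: 3 1-[2,3-bis(benzyloxy)-4-(methoxymethoxy)phenyl]ethan-1-one; 4 methyl 4-(benzyloxy)benzoate
Product: 5 1-[2,3-bis(benzyloxy)-4-(methoxymethoxy)phenyl]-3-[4-(benzyloxy)phenyl]propane-1,3-dione
Conditions: NaH (2.5 equiv), THF, 65 °C; then AcOH, 0 °C
Reagents that add atoms: none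
Why: Crossed Claisen condensation; only the methyl ketone can enolise, the ester has no α-hydrogen, and deprotonation of the diketone formed drives the equilibrium forward.

Step 4
Reactants: 5 1-[2,3-bis(benzyloxy)-4-(methoxymethoxy)phenyl]-3-[4-(benzyloxy)phenyl]propane-1,3-dione
Product: 6 1-[2,3-bis(benzyloxy)-4-(methoxymethoxy)phenyl]-3-[4-(benzyloxy)phenyl]-2-diazopropane-1,3-dione
Conditions: 4-AcNHC6H4SO2N3 (1.2 equiv), Et3N (2 equiv), MeCN, 0 °C to rt
Reagents that add atoms: 4-acetamidobenzenesulfonyl azide, CC(=O)Nc1ccc(cc1)S(=O)(=O)N=[N+]=[N-]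
Why: Regitz diazo transfer to the doubly activated methylene; an amine base is enough, so neither aroyl group is cleaved, and the acetamido reagent is the safer sulfonyl azide to handle.

Step 5
Reactants: 6 1-[2,3-bis(benzyloxy)-4-(methoxymethoxy)phenyl]-3-[4-(benzyloxy)phenyl]-2-diazopropane-1,3-dione; 7 benzyl alcohol
Product: 8 (2E)-1-[2,3-bis(benzyloxy)-4-(methoxymethoxy)phenyl]-2-(benzyloxy)-3-[4-(benzyloxy)phenyl]-3-hydroxyprop-2-en-1-one
Conditions: Rh2(OAc)4 (2 mol %), BnOH (10 equiv), toluene, 80 °C, slow addition of 6
Reagents that add atoms: none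
Why: Rh2(OAc)4-catalysed carbenoid O–H insertion, with the alcohol in large excess and the diazo compound kept dilute so that intermolecular capture prevails. The product is written as its chelated enol, whose (E) geometry is that of the internal hydrogen bond and which equilibrates freely with the diketo form.

Step 6
Reactants: 8 (2E)-1-[2,3-bis(benzyloxy)-4-(methoxymethoxy)phenyl]-2-(benzyloxy)-3-[4-(benzyloxy)phenyl]-3-hydroxyprop-2-en-1-one
Product: 9 3,5,6-tris(benzyloxy)-2-[4-(benzyloxy)phenyl]-7-(methoxymethoxy)-4H-chromen-4-one
Conditions: Pd(OAc)2 (10 mol %), 4,5-diazafluoren-9-one (20 mol %), CsOPiv (0.5 equiv), air (1 atm), PhCl, 100 °C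
Reagents that add atoms: none
Why: Proposed new method: pivalate deprotonates the enol of 8 and the diketonate binds divalent palladium; with the metal held on the enolate oxygen of the ring B side, carboxylate-assisted electrophilic palladation of the trioxygenated ring at C8a gives a seven-membered oxapalladacycle, C–O reductive elimination forms O1–C8a, and air with the diazafluorenone ligand returns zerovalent palladium to divalent palladium. The closest known reaction types are the palladium-catalysed dehydrogenative C–H/O–H cyclisations of 2-arylphenols to dibenzofurans and of 2-arylbenzoic acids to benzocoumarins, where a phenoxide or carboxylate oxygen plays the part of the enolate oxygen, and the CuI-catalysed O-arylation of 2-bromoaryl 1,3-diketones to flavones, where the same enolate oxygen closes the same ring onto C–Br instead of C–H. Ring C closes as a six-membered ring by reductive elimination from the seven-membered palladacycle, formally a 6-endo attack of oxygen on the C8a=C4a arene bond, and the (E)-enol already holds O1 and C4 cis on C2=C3. No stereocentre is formed. Three selectivities are needed: C8a over C8 is fixed by geometry, since only the ortho carbon can reach the enolate oxygen in a six-membered ring; ring A over ring B should follow from the electrophilic character of the palladation, C8a being para to the C6 benzyloxy group on the more electron-rich ring while the ortho carbons of ring B are only meta to their oxygen; and closure through O5 to the 7,8-dioxygenated isomer is excluded because O5 is a benzyl ether and not a hydroxyl. Copper salts and strong acid are left out so that the enolate is not oxygenated at its central carbon and the MOM acetal survives.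

Step 7
Reactants: 9 3,5,6-tris(benzyloxy)-2-[4-(benzyloxy)phenyl]-7-(methoxymethoxy)-4H-chromen-4-one
Product: 10 3,5,6-tris(benzyloxy)-2-[4-(benzyloxy)phenyl]-7-hydroxy-4H-chromen-4-one
Conditions: HCl (1.25 M in MeOH), MeOH/THF, 40 °C
Reagents that add atoms: none
Why: Acid-catalysed transacetalisation; the MOM acetal is exchanged into dimethoxymethane far faster than any benzyl ether is cleaved, and dilute acid at mild temperature should spare the peri benzyl ether on O5.

Step 8
Reactants: 10 3,5,6-tris(benzyloxy)-2-[4-(benzyloxy)phenyl]-7-hydroxy-4H-chromen-4-one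
Product: 11 3,5,6-tris(benzyloxy)-2-[4-(benzyloxy)phenyl]-4-oxo-4H-chromen-7-yl 2,2,2-trichloroethyl sulfate
Conditions: Cl3CCH2OSO2Cl (1.5 equiv), Et3N (2 equiv), DMAP (0.2 equiv), THF, 0 °C to rt
Reagents that add atoms: 2,2,2-trichloroethyl chlorosulfate, ClS(=O)(=O)OCC(Cl)(Cl)Cl
Why: O-sulfation of the only free hydroxyl, the acidic 7-OH, by a chlorosulfate ester; the neutral sulfate diester formed can be purified on silica.

Step 9
Reactants: 11 3,5,6-tris(benzyloxy)-2-[4-(benzyloxy)phenyl]-4-oxo-4H-chromen-7-yl 2,2,2-trichloroethyl sulfate
Product: 13 3,5,6-trihydroxy-2-(4-hydroxyphenyl)-4-oxo-4H-chromen-7-yl hydrogen sulfate, via ammonium sulfate salt 12 (not isolated)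
Conditions: 10% Pd/C, HCO2NH4 (15 equiv), MeOH/THF, rt, N2; then sulfonic acid cation-exchange resin (H+ form), H2O/MeOH, 0 °C, freeze-drying
Reagents that add atoms: none
Why: Catalytic transfer hydrogenolysis cleaves the four benzyl ethers and reductively fragments the trichloroethyl group, unmasking the sulfate monoester as its ammonium salt in buffered, non-acidic medium. The chromenone C2=C3 bond is not reduced under these conditions, and a brief cold cation exchange gives the acid form.

## Compound list

1 | 1-(2,3,4-trihydroxyphenyl)ethan-1-one | CC(=O)c1ccc(O)c(O)c1O | starting material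
2 | 1-[2,3-dihydroxy-4-(methoxymethoxy)phenyl]ethan-1-one | CC(=O)c1ccc(OCOC)c(O)c1O | intermediate
3 | 1-[2,3-bis(benzyloxy)-4-(methoxymethoxy)phenyl]ethan-1-one | CC(=O)c1ccc(OCOC)c(OCc2ccccc2)c1OCc1ccccc1 | intermediate
4 | methyl 4-(benzyloxy)benzoate | COC(=O)c1ccc(OCc2ccccc2)cc1 | starting material
5 | 1-[2,3-bis(benzyloxy)-4-(methoxymethoxy)phenyl]-3-[4-(benzyloxy)phenyl]propane-1,3-dione | O=C(CC(=O)c1ccc(OCc2ccccc2)cc1)c1ccc(OCOC)c(OCc2ccccc2)c1OCc1ccccc1 | intermediate
6 | 1-[2,3-bis(benzyloxy)-4-(methoxymethoxy)phenyl]-3-[4-(benzyloxy)phenyl]-2-diazopropane-1,3-dione | O=C(C(=[N+]=[N-])C(=O)c1ccc(OCc2ccccc2)cc1)c1ccc(OCOC)c(OCc2ccccc2)c1OCc1ccccc1 | intermediate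
7 | benzyl alcohol | OCc1ccccc1 | starting material
8 | (2E)-1-[2,3-bis(benzyloxy)-4-(methoxymethoxy)phenyl]-2-(benzyloxy)-3-[4-(benzyloxy)phenyl]-3-hydroxyprop-2-en-1-one | O/C(c1ccc(OCc2ccccc2)cc1)=C(OCc1ccccc1)\C(=O)c1ccc(OCOC)c(OCc2ccccc2)c1OCc1ccccc1 | intermediate
9 | 3,5,6-tris(benzyloxy)-2-[4-(benzyloxy)phenyl]-7-(methoxymethoxy)-4H-chromen-4-one | O=c1c(OCc2ccccc2)c(-c2ccc(OCc3ccccc3)cc2)oc2cc(OCOC)c(OCc3ccccc3)c(OCc3ccccc3)c12 | intermediate
10 | 3,5,6-tris(benzyloxy)-2-[4-(benzyloxy)phenyl]-7-hydroxy-4H-chromen-4-one | O=c1c(OCc2ccccc2)c(-c2ccc(OCc3ccccc3)cc2)oc2cc(O)c(OCc3ccccc3)c(OCc3ccccc3)c12 | intermediate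
11 | 3,5,6-tris(benzyloxy)-2-[4-(benzyloxy)phenyl]-4-oxo-4H-chromen-7-yl 2,2,2-trichloroethyl sulfate | O=c1c(OCc2ccccc2)c(-c2ccc(OCc3ccccc3)cc2)oc2cc(OS(=O)(=O)OCC(Cl)(Cl)Cl)c(OCc3ccccc3)c(OCc3ccccc3)c12 | intermediate
12 | ammonium 3,5,6-trihydroxy-2-(4-hydroxyphenyl)-4-oxo-4H-chromen-7-yl sulfate | O=c1c(O)c(-c2ccc(O)cc2)oc2cc(OS(=O)(=O)[O-])c(O)c(O)c12.[NH4+] | intermediate
13 | 3,5,6-trihydroxy-2-(4-hydroxyphenyl)-4-oxo-4H-chromen-7-yl hydrogen sulfate | O=c1c(O)c(-c2ccc(O)cc2)oc2cc(OS(=O)(=O)O)c(O)c(O)c12 | target

## Step count and least certain steps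

Total: 9 steps. Longest linear sequence: 9 steps (1 to 13); 4 and 7 enter as purchased partners in steps 3 and 5.

**Step 6 (key step, proposed new method).**
- **What may go wrong:** The closure may take place onto ring B, because both aryl ketone rings offer ortho C–H bonds to the same diketonate and the C–H cleavage may follow C–H acidity rather than arene nucleophilicity. The catalyst may be arrested as a stable bis(diketonate) chelate. C–O reductive elimination from divalent palladium may be too slow to turn over. The enolate may be oxygenated and cleaved at its central carbon by air.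
- **Fallback (known chemistry only; sets out from 2, comes back at 9):** a bromine is placed on C8a while O6 is a free phenol, and the ring is closed by copper-catalysed O-arylation.
  - Mono-allylation of 2 at the unchelated 3-OH (allyl bromide, K2CO3, acetone) gives 1-[2-hydroxy-4-(methoxymethoxy)-3-(prop-2-en-1-yloxy)phenyl]ethan-1-one F1.
  - Benzylation of the chelated hydroxyl (BnBr, K2CO3, DMF, 60 °C) gives 1-[2-(benzyloxy)-4-(methoxymethoxy)-3-(prop-2-en-1-yloxy)phenyl]ethan-1-one F2.
  - Removal of the allyl group (Pd(PPh3)4, morpholine, THF) gives 1-[2-(benzyloxy)-3-hydroxy-4-(methoxymethoxy)phenyl]ethan-1-one F3.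
  - The only free phenol of F3 has both ortho positions blocked and should direct NBS (MeCN, 0 °C) to its para carbon, giving 1-[2-(benzyloxy)-6-bromo-3-hydroxy-4-(methoxymethoxy)phenyl]ethan-1-one F4.
  - Benzylation gives 1-[2,3-bis(benzyloxy)-6-bromo-4-(methoxymethoxy)phenyl]ethan-1-one F5.
  - Claisen condensation with 4 as in step 3 gives 1-[2,3-bis(benzyloxy)-6-bromo-4-(methoxymethoxy)phenyl]-3-[4-(benzyloxy)phenyl]propane-1,3-dione F6.
  - Diazo transfer as in step 4 gives 1-[2,3-bis(benzyloxy)-6-bromo-4-(methoxymethoxy)phenyl]-3-[4-(benzyloxy)phenyl]-2-diazopropane-1,3-dione F7.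
  - O–H insertion into 7 as in step 5 gives 2-(benzyloxy)-1-[2,3-bis(benzyloxy)-6-bromo-4-(methoxymethoxy)phenyl]-3-[4-(benzyloxy)phenyl]propane-1,3-dione F8 (racemic, enolisable).
  - CuI (10 mol %) with K2CO3 in DMF at 100 °C then joins the enolate oxygen to the brominated carbon and gives 9.
  - The bromine fixes both the ring and the position, at the price of eight extra operations.

**Step 5.**
- **What may go wrong:** The carbenoid may be captured intramolecularly by the oxygen of the neighbouring ortho benzyl ether (oxonium ylide formation followed by benzyl shift) before benzyl alcohol intercepts it, because that oxygen sits five atoms from the carbenoid carbon.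
- **Fallback (sets out from 3, comes back at 8; 5 and 6 are not needed):** the oxygen is put on the methyl ketone before the condensation.
  - Silylation of 3 (TMSOTf, Et3N, CH2Cl2, 0 °C) gives ({1-[2,3-bis(benzyloxy)-4-(methoxymethoxy)phenyl]ethenyl}oxy)(trimethyl)silane F9.
  - Rubottom oxidation (mCPBA, NaHCO3, CH2Cl2, 0 °C; then K2CO3, MeOH) gives 1-[2,3-bis(benzyloxy)-4-(methoxymethoxy)phenyl]-2-hydroxyethan-1-one F10.
  - Neutral benzylation (BnBr, Ag2O, CH2Cl2) gives 2-(benzyloxy)-1-[2,3-bis(benzyloxy)-4-(methoxymethoxy)phenyl]ethan-1-one F11.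
  - Crossed Claisen condensation of its enolate with 4 (LiN(SiMe3)2, THF, −78 °C to rt) gives 8 without any diazo compound.

**Step 1.**
- **What may go wrong:** Alkylation may not stop at O4 and may spread to O3, since only the difference in acidity holds it back.
- **Fallback (sets out from 1, comes back at 3; 2 is bypassed):** the selection is moved to chelation and to dianion reactivity.
  - Heating 1 with Ph2CCl2 (170 °C) ties the two unchelated oxygens together as 1-(4-hydroxy-2,2-diphenyl-2H-1,3-benzodioxol-5-yl)ethan-1-one F12.
  - Benzylation of the remaining chelated hydroxyl (BnBr, K2CO3, DMF) gives 1-[4-(benzyloxy)-2,2-diphenyl-2H-1,3-benzodioxol-5-yl]ethan-1-one F13.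
  - Hydrolysis of the ketal (AcOH/H2O, 100 °C) gives 1-[2-(benzyloxy)-3,4-dihydroxyphenyl]ethan-1-one F14.
  - Its dianion (NaH, 2.0 equiv, DMSO) should be benzylated by one equivalent of BnBr at the less stabilised and more nucleophilic oxygen meta to the acetyl group, giving 1-[2,3-bis(benzyloxy)-4-hydroxyphenyl]ethan-1-one F15.
  - The single hydroxyl left is then converted into its MOM ether (MOMCl, i-Pr2NEt, CH2Cl2), giving 3.

**Step 9.**
- **What may go wrong:** Hydrogenolysis of the crowded benzyl ethers on O5 and O6 may be incomplete. Dechlorination may stall short of fragmentation and leave a partly reduced haloethyl sulfate. Sulfate may be lost during the acid exchange.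
- **Fallback (sets out from 10, comes back at 12; 11 is bypassed):** the sulfate is introduced unprotected and only benzyl groups are left to remove.
  - Treatment of 10 with SO3·pyridine in pyridine at 50 °C, then aqueous NH4HCO3, gives ammonium 3,5,6-tris(benzyloxy)-2-[4-(benzyloxy)phenyl]-4-oxo-4H-chromen-7-yl sulfate F16.
  - Hydrogenolysis (H2, 1 atm, Pd/C, MeOH/THF) then gives 12, which is treated as in the second part of step 9.

## Further compounds

F1 | step 6 | 1-[2-hydroxy-4-(methoxymethoxy)-3-(prop-2-en-1-yloxy)phenyl]ethan-1-one | CC(=O)c1ccc(OCOC)c(OCC=C)c1O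
F2 | step 6 | 1-[2-(benzyloxy)-4-(methoxymethoxy)-3-(prop-2-en-1-yloxy)phenyl]ethan-1-one | CC(=O)c1ccc(OCOC)c(OCC=C)c1OCc1ccccc1
F3 | step 6 | 1-[2-(benzyloxy)-3-hydroxy-4-(methoxymethoxy)phenyl]ethan-1-one | CC(=O)c1ccc(OCOC)c(O)c1OCc1ccccc1
F4 | step 6 | 1-[2-(benzyloxy)-6-bromo-3-hydroxy-4-(methoxymethoxy)phenyl]ethan-1-one | CC(=O)c1c(Br)cc(OCOC)c(O)c1OCc1ccccc1
F5 | step 6 | 1-[2,3-bis(benzyloxy)-6-bromo-4-(methoxymethoxy)phenyl]ethan-1-one | CC(=O)c1c(Br)cc(OCOC)c(OCc2ccccc2)c1OCc1ccccc1
F6 | step 6 | 1-[2,3-bis(benzyloxy)-6-bromo-4-(methoxymethoxy)phenyl]-3-[4-(benzyloxy)phenyl]propane-1,3-dione | O=C(CC(=O)c1ccc(OCc2ccccc2)cc1)c1c(Br)cc(OCOC)c(OCc2ccccc2)c1OCc1ccccc1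
F7 | step 6 | 1-[2,3-bis(benzyloxy)-6-bromo-4-(methoxymethoxy)phenyl]-3-[4-(benzyloxy)phenyl]-2-diazopropane-1,3-dione | O=C(C(=[N+]=[N-])C(=O)c1ccc(OCc2ccccc2)cc1)c1c(Br)cc(OCOC)c(OCc2ccccc2)c1OCc1ccccc1
F8 | step 6 | 2-(benzyloxy)-1-[2,3-bis(benzyloxy)-6-bromo-4-(methoxymethoxy)phenyl]-3-[4-(benzyloxy)phenyl]propane-1,3-dione (racemic) | O=C(C(OCc1ccccc1)C(=O)c1ccc(OCc2ccccc2)cc1)c1c(Br)cc(OCOC)c(OCc2ccccc2)c1OCc1ccccc1
F9 | step 5 | ({1-[2,3-bis(benzyloxy)-4-(methoxymethoxy)phenyl]ethenyl}oxy)(trimethyl)silane | C=C(O[Si](C)(C)C)c1ccc(OCOC)c(OCc2ccccc2)c1OCc1ccccc1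
F10 | step 5 | 1-[2,3-bis(benzyloxy)-4-(methoxymethoxy)phenyl]-2-hydroxyethan-1-one | OCC(=O)c1ccc(OCOC)c(OCc2ccccc2)c1OCc1ccccc1
F11 | step 5 | 2-(benzyloxy)-1-[2,3-bis(benzyloxy)-4-(methoxymethoxy)phenyl]ethan-1-one | O=C(COCc1ccccc1)c1ccc(OCOC)c(OCc2ccccc2)c1OCc1ccccc1
F12 | step 1 | 1-(4-hydroxy-2,2-diphenyl-2H-1,3-benzodioxol-5-yl)ethan-1-one | CC(=O)c1ccc2OC(c3ccccc3)(c3ccccc3)Oc2c1O
F13 | step 1 | 1-[4-(benzyloxy)-2,2-diphenyl-2H-1,3-benzodioxol-5-yl]ethan-1-one | CC(=O)c1ccc2OC(c3ccccc3)(c3ccccc3)Oc2c1OCc1ccccc1
F14 | step 1 | 1-[2-(benzyloxy)-3,4-dihydroxyphenyl]ethan-1-one | CC(=O)c1ccc(O)c(O)c1OCc1ccccc1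
F15 | step 1 | 1-[2,3-bis(benzyloxy)-4-hydroxyphenyl]ethan-1-one | CC(=O)c1ccc(O)c(OCc2ccccc2)c1OCc1ccccc1
F16 | step 9 | ammonium 3,5,6-tris(benzyloxy)-2-[4-(benzyloxy)phenyl]-4-oxo-4H-chromen-7-yl sulfate | O=c1c(OCc2ccccc2)c(-c2ccc(OCc3ccccc3)cc2)oc2cc(OS(=O)(=O)[O-])c(OCc3ccccc3)c(OCc3ccccc3)c12.[NH4+]
A1 | alternative 1 | methyl 5-(benzyloxy)-6-[4-(benzyloxy)phenyl]-2-methyl-4-oxo-4H-pyran-3-carboxylate | COC(=O)c1c(C)oc(-c2ccc(OCc3ccccc3)cc2)c(OCc2ccccc2)c1=O
A2 | alternative 1 | methyl 2-(benzyloxy)acetate | COC(=O)COCc1ccccc1
A3 | alternative 1 | 3,6-bis(benzyloxy)-2-[4-(benzyloxy)phenyl]-5,7-dihydroxy-4H-chromen-4-one | O=c1c(OCc2ccccc2)c(-c2ccc(OCc3ccccc3)cc2)oc2cc(O)c(OCc3ccccc3)c(O)c12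
A4 | alternative 2 | (2E)-2-(benzyloxy)-3-[4-(benzyloxy)phenyl]-3-[4-(benzyloxy)-3,5-bis(prop-2-en-1-yloxy)phenoxy]prop-2-enoic acid | OC(=O)/C(OCc1ccccc1)=C(\Oc1cc(OCC=C)c(OCc2ccccc2)c(OCC=C)c1)c1ccc(OCc2ccccc2)cc1
A5 | alternative 2 | 5,7-bis(allyloxy)-3,6-bis(benzyloxy)-2-[4-(benzyloxy)phenyl]-4H-chromen-4-one | O=c1c(OCc2ccccc2)c(-c2ccc(OCc3ccccc3)cc2)oc2cc(OCC=C)c(OCc3ccccc3)c(OCC=C)c12
A6 | alternative 3 | 4-{5-(benzyloxy)-6-[4-(benzyloxy)phenyl]-4-oxo-4H-pyran-2-yl}-2,3-bis[(4-methoxybenzyl)oxy]cyclobut-2-en-1-one (racemic) | O=C1C(OCc2ccc(OC)cc2)=C(OCc2ccc(OC)cc2)C1c1cc(=O)c(OCc2ccccc2)c(-c2ccc(OCc3ccccc3)cc2)o1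
A7 | alternative 3 | 3-(benzyloxy)-2-[4-(benzyloxy)phenyl]-5-hydroxy-6,7-bis[(4-methoxybenzyl)oxy]-4H-chromen-4-one | O=c1c(OCc2ccccc2)c(-c2ccc(OCc3ccccc3)cc2)oc2cc(OCc3ccc(OC)cc3)c(OCc3ccc(OC)cc3)c(O)c12
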